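(Readings and results are calculated for substances that don't exist; the scatter is artificial.)

The ratio of free monomer to initiator is 100 to one in both new flasks, and that ratio, trimmed by the protic impurity, is where you should look for the chain length.

common to all: free monomer 20 mM; initiator 1 mol%

|  | protic impurity | remark | time |
|---|---|---|---|
| south-east | 0.43 mM | run made earlier |  |
| south-west | 0.78 mM | run made earlier |  |
| west | 0.84 mM | run made earlier |  |
| Saturday's | 1.00 mM |  | 8.0 min |
| Sunday's | 0.600 mM |  | 8.0 min |

| run | time / min | monomer in chains / % |
|---|---|---|
| south-east | 0.417 | 49 |
| south-east | 0.833 | 69 |
| south-east | 1.50 | 81 |
| south-east | 3.00 | 91 |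
| south-east | 6.00 | 94 |
| south-west | 1.00 | 72 |
| south-west | 2.50 | 87 |
| south-west | 3.00 | 90 |
| south-west | 5.00 | 94 |
| south-west | 6.00 | 98 |
| west | 0.417 | 43 |
| west | 0.833 | 68 |
| west | 1.50 | 76 |
| west | 3.00 | 88 |
| west | 6.00 | 95 |

(scatter of a reading: 2 percentage points)

- the average divides the monomer in chains by the number of chains, living and dead together; two radicals that join make one chain
- the numbers in the tables scatter by 2 percentage points (one standard deviation)
- what may be going on: 2 growing radical -> dead chain; free monomer + growing radical -> monomer in chains + growing radical; protic impurity + free monomer -> quenched substrate; free monomer + initiating radical -> growing radical + monomer in chains; initiator -> 2 initiating radical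
- the earlier runs do not show the number of chains; that part of a forecast is a guess

* which of the two ends with the longer chains by the average number of monomer units in a chain (living and dead chains, two that joined counted as one) ("neither" if they lie within 10%) (Saturday's / Sunday's / neither)
* average number of monomer units in a chain (living and dead chains, two that joined counted as one) at the end, Saturday's
* average number of monomer units in a chain (living and dead chains, two that joined counted as one) at the end, Sunday's

Start with the rate in the south-east run. Over its first 0.417 min, monomer enters chains at 1.18 /min of the charge, and between 1.50 min and 6.00 min at 0.0289 /min, so the later rate is lower by a factor of 40.8. Now take the rate per unit of free monomer, counting the impurity's share as lost. It goes from 1.67 /min to 0.328 /min. That is a factor of 5.09, which fits fewer growing radicals, and the remaining factor of 8.02 is free monomer used up. Both are readings with their scatter. Even with this slowing, the south-east run reads nearly all of the monomer the impurity spares in chains by 6.00 min.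

So the chain count remains to be found, and this part is a guess. Take the balance of initiator, which at 0.200 mM is charged in a smaller amount than the protic impurity or the free monomer. One initiator gives two initiating radicals, each starts a growing radical, and two growing radicals join into one dead chain, so one initiator ends as one chain. Divide free monomer charged less protic impurity by initiator charged and you have the balance length, my estimate of the number-average degree of polymerisation: 95.0 for Saturday's flask and 97.0 for Sunday's. They stand 2.11% apart, so I say neither.

The forecast gave 86 for Saturday's and 89 for Sunday's, “a difference of only a few percent, so neither”; its lengths are lower than mine, though its choice is the same. The flasks give 93.5 for Saturday's and 95.5 for Sunday's, so neither.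

    2 growing radical → dead chain (k = 2.60 × 10⁷ /M/s)
    free monomer + growing radical → monomer in chains + growing radical, rate k2*[growing radical]*[free monomer] (k = 84000 /M/s)
    protic impurity + free monomer → quenched substrate (k = 40.0 /M/s)
    free monomer + initiating radical → growing radical + monomer in chains (k = 2.70 × 10⁶ /M/s)
    initiator → 2 initiating radical (k = 0.0130 /s)

Saturday's flask ends at 93.5 against its balance length of 95.0. The neighbour with 4 mol% initiator has a balance length of 23.8 but gives 30.0, with free monomer at 0% and 0.329 mM initiating radical still standing. Saturday's flask has nearly come to rest: from 8.00 min to 80.0 min, free monomer goes from 1.65% to 1.36%, dead chain stands at 0.200 mM, and the length moves from 93.5 to 93.6.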